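**Strategy.** Everything rests on cutting the bond between the benzylic carbon C1 of the 1,2-dihydronaphthalene and C3′ of the 2-pyranone. C1 is benzylic to the catechol ring (O at C6 para to C8a) and stands 1,3 to the carboxyl-bearing C3: this donor–acceptor pattern is stored as an enantiopure aryl cyclopropane triester. C3′, the α-carbon of the lactone carbonyl C2′, is made nucleophilic by a temporary 4′-hydroxyl. Lewis-acid SN2 opening of the cyclopropane by the 4-hydroxy-2-pyranone forms C1–C3′ with inversion, fixes C1, keeps C2 and leaves a malonate at C3 for the later closure of the carbocycle (C3=C4); the extra hydroxyl leaves as its triflate.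

Key step: step 4

Remark: pyranone atoms carry primes; di-tert-butyl 2-bromomalonate is taken as a catalogue compound (otherwise one step from di-tert-butyl malonate and NBS).

Step 1
Reactants: 1 methyl acetoacetate; 2 di-tert-butyl oxalate
Product: 4 tert-butyl 4-hydroxy-2-oxo-2H-pyran-6-carboxylate, via triketo diester 3 (not isolated)
Conditions: LDA (3 equiv), THF, −78 °C; 2, −78 → 0 °C; aq. HCl; then DBU, PhMe, 80 °C
Reagents that add atoms: none
Why: Claisen γ-acylation of the acetoacetate dianion by the oxalate and base-induced lactonisation of the C5 enol onto the methyl ester (the cyclisation that gives triacetic acid lactone) should give the 4-hydroxy-2-pyranone with the tert-butyl ester at C6; no stereocentre is formed.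

Step 2
Reactants: 5 (E)-3-(3,4-dimethoxyphenyl)prop-2-enal; 6 di-tert-butyl 2-bromomalonate
Product: 7 di-tert-butyl (2R,3S)-3-(3,4-dimethoxyphenyl)-2-formylcyclopropane-1,1-dicarboxylate
Conditions: (S)-α,α-diphenylprolinol trimethylsilyl ether (20 mol%), 2,6-lutidine (1.1 equiv), CH2Cl2, 0 °C
Reagents that add atoms: none
Why: Michael-initiated ring closure under iminium/enamine catalysis: the (S)-catalyst shields the Re face of C-β so that the bromomalonate adds to the Si face (aryl carbon S), and 3-exo-tet alkylation of the enamine then places the formyl group trans to the aryl group (2R).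

Step 3
Reactants: 7 di-tert-butyl (2R,3S)-3-(3,4-dimethoxyphenyl)-2-formylcyclopropane-1,1-dicarboxylate
Product: 9 tri-tert-butyl (2R,3S)-3-(3,4-dimethoxyphenyl)cyclopropane-1,1,2-tricarboxylate, via cyclopropane acid 8 (not isolated)
Conditions: NaClO2, NaH2PO4, 2-methyl-2-butene, t-BuOH–H2O, 0 °C; extractive work-up; then O-tert-butyl-N,N'-diisopropylisourea, CH2Cl2, rt
Reagents that add atoms: sodium chlorite [Na+].[O-]Cl=O; O-tert-butyl-N,N'-diisopropylisourea CC(C)N=C(OC(C)(C)C)NC(C)C
Why: Pinnick oxidation (HOCl trapped by 2-methyl-2-butene) and acid-free tert-butylation with the isourea should give the bulky ester without opening the acid-sensitive donor–acceptor cyclopropane or touching either stereocentre; the tert-butyl ester later prevents lactonisation onto the pyranone 4′-OH.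

Step 4
Reactants: 9 tri-tert-butyl (2R,3S)-3-(3,4-dimethoxyphenyl)cyclopropane-1,1,2-tricarboxylate; 4 tert-butyl 4-hydroxy-2-oxo-2H-pyran-6-carboxylate
Product: 10 tri-tert-butyl (2R,3R)-3-[6-(tert-butoxycarbonyl)-4-hydroxy-2-oxo-2H-pyran-3-yl]-3-(3,4-dimethoxyphenyl)propane-1,1,2-tricarboxylate
Conditions: Sc(OTf)3 (10 mol%), 4 Å MS, ClCH2CH2Cl, −20 °C → rt
Reagents that add atoms: none
Why: Sc(III) chelates the geminal diester of 9 and polarises the bond between the malonate carbon (later C3) and the benzylic carbon (later C1), which the enol carbon C3′ of 4 (flanked by the lactone C2′=O and C4′–OH) attacks from the rear; proton transfer from the enol to the scandium malonate should release 10 and the catalyst. The closest known reaction type is the Lewis-acid-catalysed homo-Michael (Friedel–Crafts-type) opening of 2-aryl cyclopropane-1,1-diesters by indoles, naphthols and enolised 1,3-dicarbonyl compounds, which runs with inversion at the benzylic carbon. No ring is closed: the three-membered ring is opened and its strain pays for the C–C bond. C1 is set (R) by inversion of the (S) aryl carbon of 9, itself fixed by the organocatalyst of step 2, and C2 (R) is carried through untouched, so the 1,2-trans pattern of the target is already in place. The step needs cleavage of the malonate–benzyl bond and not the C2–benzyl bond (only the former is chelate-activated and ends in a doubly stabilised anion), C- over O-alkylation and C3′ over C5′ (C-alkylation is usual for 4-hydroxy-2-pyranones with benzylic electrophiles, and C5′ is deactivated by the ester), and an SN2-like course. The last should be secured by the low temperature and by the electron-withdrawing ester at C2 next to the benzylic carbon; a C1 epimer from cation leakage would be a diastereomer (C2 is fixed) that chromatography removes, so the enantiomeric purity is not at stake.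

Step 5
Reactants: 10 tri-tert-butyl (2R,3R)-3-[6-(tert-butoxycarbonyl)-4-hydroxy-2-oxo-2H-pyran-3-yl]-3-(3,4-dimethoxyphenyl)propane-1,1,2-tricarboxylate
Product: 11 tri-tert-butyl (2R,3R)-3-[6-(tert-butoxycarbonyl)-2-oxo-4-(trifluoromethylsulfonyloxy)-2H-pyran-3-yl]-3-(3,4-dimethoxyphenyl)propane-1,1,2-tricarboxylate
Conditions: Tf2O, pyridine, CH2Cl2, −78 → 0 °C
Reagents that add atoms: trifluoromethanesulfonic anhydride O=S(=O)(OS(=O)(=O)C(F)(F)F)C(F)(F)F
Why: O-sulfonylation of the acidic enol (a vinylogous carboxylic acid) turns the temporary activating oxygen into a vinylogous acyl triflate; pyridine is too weak a base to touch the C–H acidic sites.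

Step 6
Reactants: 11 tri-tert-butyl (2R,3R)-3-[6-(tert-butoxycarbonyl)-2-oxo-4-(trifluoromethylsulfonyloxy)-2H-pyran-3-yl]-3-(3,4-dimethoxyphenyl)propane-1,1,2-tricarboxylate
Product: 12 tri-tert-butyl (2R,3R)-3-[6-(tert-butoxycarbonyl)-2-oxo-2H-pyran-3-yl]-3-(3,4-dimethoxyphenyl)propane-1,1,2-tricarboxylate
Conditions: Pd(OAc)2 (5 mol%), dppf, HCO2H, Et3N, DMF, 60 °C
Reagents that add atoms: none
Why: Pd-catalysed formate reduction of the enol triflate (oxidative addition, formate decarboxylation to Pd–H, reductive elimination) should replace OTf by H and reveal the 2-pyranone while esters and arene stay untouched.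

Step 7
Reactants: 12 tri-tert-butyl (2R,3R)-3-[6-(tert-butoxycarbonyl)-2-oxo-2H-pyran-3-yl]-3-(3,4-dimethoxyphenyl)propane-1,1,2-tricarboxylate
Product: 13 tri-tert-butyl (2R,3R)-3-[6-(tert-butoxycarbonyl)-2-oxo-2H-pyran-3-yl]-3-(2-formyl-4,5-dimethoxyphenyl)propane-1,1,2-tricarboxylate
Conditions: Cl2CHOMe, TiCl4, CH2Cl2, −78 °C; cold aq. NaHCO3
Reagents that add atoms: dichloromethyl methyl ether COC(Cl)Cl; water O
Why: Rieche formylation should take place at the ring carbon ortho to the benzylic substituent and para to the 3-methoxy group, the usual site of electrophilic substitution in 4-alkylveratroles, and the low temperature should keep the tert-butyl esters on.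

Step 8
Reactants: 13 tri-tert-butyl (2R,3R)-3-[6-(tert-butoxycarbonyl)-2-oxo-2H-pyran-3-yl]-3-(2-formyl-4,5-dimethoxyphenyl)propane-1,1,2-tricarboxylate
Product: 15 (1R,2R)-1-(6-carboxy-2-oxo-2H-pyran-3-yl)-6,7-dimethoxy-1,2-dihydronaphthalene-2,3-dicarboxylic acid, via tetra-acid aldehyde 14 (not isolated)
Conditions: TFA–CH2Cl2, rt; evaporate; pyridine, 80 °C
Reagents that add atoms: none
Why: Acidolysis of the four tert-butyl esters followed by intramolecular Knoevenagel–Doebner condensation of the substituted malonic acid with the ortho aldehyde (6-exo-trig aldol, then loss of CO2 and water) should close the carbocycle as the arene-conjugated C3=C4 acid; C1 and C2 are not involved and the 1,2-trans diacid is also the thermodynamically favoured isomer.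

Step 9
Reactants: 15 (1R,2R)-1-(6-carboxy-2-oxo-2H-pyran-3-yl)-6,7-dimethoxy-1,2-dihydronaphthalene-2,3-dicarboxylic acid
Product: 16 (1R,2R)-1-(6-carboxy-2-oxo-2H-pyran-3-yl)-6,7-dihydroxy-1,2-dihydronaphthalene-2,3-dicarboxylic acid (CNP0420981.1)
Conditions: BBr3, CH2Cl2, −78 → 0 °C; H2O
Reagents that add atoms: none
Why: BBr3 demethylation of the two aryl methyl ethers (bromide attack on the methyl of the aryloxonium–borane complexes) is the standard last step for catechol acids and should leave the pyranone, the acrylic acid and both stereocentres unchanged.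

**Compound list**

1 | methyl acetoacetate | CC(=O)CC(=O)OC | starting material
2 | di-tert-butyl oxalate | CC(C)(C)OC(=O)C(=O)OC(C)(C)C | starting material
3 | 6-tert-butyl 1-methyl 3,5-dioxohexanedioate | COC(=O)CC(=O)CC(=O)C(=O)OC(C)(C)C | intermediate
4 | tert-butyl 4-hydroxy-2-oxo-2H-pyran-6-carboxylate | CC(C)(C)OC(=O)c1cc(O)cc(=O)o1 | intermediate
5 | (E)-3-(3,4-dimethoxyphenyl)prop-2-enal | COc1ccc(/C=C/C=O)cc1OC | starting material
6 | di-tert-butyl 2-bromomalonate | CC(C)(C)OC(=O)C(Br)C(=O)OC(C)(C)C | starting material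
7 | di-tert-butyl (2R,3S)-3-(3,4-dimethoxyphenyl)-2-formylcyclopropane-1,1-dicarboxylate | O=C[C@@H]1[C@@H](c2ccc(OC)c(OC)c2)C1(C(=O)OC(C)(C)C)C(=O)OC(C)(C)C | intermediate
8 | (1R,3S)-2,2-bis(tert-butoxycarbonyl)-3-(3,4-dimethoxyphenyl)cyclopropane-1-carboxylic acid | O=C(O)[C@@H]1[C@@H](c2ccc(OC)c(OC)c2)C1(C(=O)OC(C)(C)C)C(=O)OC(C)(C)C | intermediate
9 | tri-tert-butyl (2R,3S)-3-(3,4-dimethoxyphenyl)cyclopropane-1,1,2-tricarboxylate | CC(C)(C)OC(=O)[C@@H]1[C@@H](c2ccc(OC)c(OC)c2)C1(C(=O)OC(C)(C)C)C(=O)OC(C)(C)C | intermediate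
10 | tri-tert-butyl (2R,3R)-3-[6-(tert-butoxycarbonyl)-4-hydroxy-2-oxo-2H-pyran-3-yl]-3-(3,4-dimethoxyphenyl)propane-1,1,2-tricarboxylate | CC(C)(C)OC(=O)[C@H]([C@H](c1ccc(OC)c(OC)c1)c1c(O)cc(C(=O)OC(C)(C)C)oc1=O)C(C(=O)OC(C)(C)C)C(=O)OC(C)(C)C | intermediate
11 | tri-tert-butyl (2R,3R)-3-[6-(tert-butoxycarbonyl)-2-oxo-4-(trifluoromethylsulfonyloxy)-2H-pyran-3-yl]-3-(3,4-dimethoxyphenyl)propane-1,1,2-tricarboxylate | CC(C)(C)OC(=O)[C@H]([C@H](c1ccc(OC)c(OC)c1)c1c(OS(=O)(=O)C(F)(F)F)cc(C(=O)OC(C)(C)C)oc1=O)C(C(=O)OC(C)(C)C)C(=O)OC(C)(C)C | intermediate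
12 | tri-tert-butyl (2R,3R)-3-[6-(tert-butoxycarbonyl)-2-oxo-2H-pyran-3-yl]-3-(3,4-dimethoxyphenyl)propane-1,1,2-tricarboxylate | CC(C)(C)OC(=O)[C@H]([C@H](c1ccc(OC)c(OC)c1)c1ccc(C(=O)OC(C)(C)C)oc1=O)C(C(=O)OC(C)(C)C)C(=O)OC(C)(C)C | intermediate
13 | tri-tert-butyl (2R,3R)-3-[6-(tert-butoxycarbonyl)-2-oxo-2H-pyran-3-yl]-3-(2-formyl-4,5-dimethoxyphenyl)propane-1,1,2-tricarboxylate | CC(C)(C)OC(=O)[C@H]([C@H](c1cc(OC)c(OC)cc1C=O)c1ccc(C(=O)OC(C)(C)C)oc1=O)C(C(=O)OC(C)(C)C)C(=O)OC(C)(C)C | intermediate
14 | (2R,3R)-3-(6-carboxy-2-oxo-2H-pyran-3-yl)-3-(2-formyl-4,5-dimethoxyphenyl)propane-1,1,2-tricarboxylic acid | O=C(O)[C@H]([C@H](c1cc(OC)c(OC)cc1C=O)c1ccc(C(=O)O)oc1=O)C(C(=O)O)C(=O)O | intermediate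
15 | (1R,2R)-1-(6-carboxy-2-oxo-2H-pyran-3-yl)-6,7-dimethoxy-1,2-dihydronaphthalene-2,3-dicarboxylic acid | O=C(O)C1=Cc2cc(OC)c(OC)cc2[C@H](c2ccc(C(=O)O)oc2=O)[C@H]1C(=O)O | intermediate
16 | (1R,2R)-1-(6-carboxy-2-oxo-2H-pyran-3-yl)-6,7-dihydroxy-1,2-dihydronaphthalene-2,3-dicarboxylic acid | O=C(O)C1=Cc2cc(O)c(O)cc2[C@H](c2ccc(C(=O)O)oc2=O)[C@H]1C(=O)O | target

**Step count and risks**

Total step count: 9. Longest linear sequence: 8 steps (steps 2 to 9, from 5 to 16); step 1 is a one-step side branch.

Steps most likely to fail: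

Step 4 (key step). The opening may run through a free benzylic cation, which would scramble C1, or it may stop at O-alkylation of the enol. Fallback, setting out from 5 and 4 and coming back at 10: the bond is made first and under catalyst control. Iminium-catalysed Michael addition of 4 to enal 5 with (R)-α,α-diphenylprolinol trimethylsilyl ether should give the bicyclic lactol F1 with the benzylic carbon R. Photoredox organocatalytic α-alkylation of its open-chain aldehyde with bromomalonate 6 (chiral imidazolidinone, Ru(bpy)3Cl2, 2,6-lutidine, blue light) should then give the malonyl lactol F2. Oxidation of the lactol with TEMPO/PhI(OAc)2 gives the enol lactone F3, which LiOtBu (THF, −40 °C) opens at the acyl carbon to the tert-butyl ester 10.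

Step 7. Formylation may occur at the wrong ring position, or tert-butyl esters may be lost under TiCl4 with acylation chemistry following. Fallback, setting out from 12 and coming back at 13: bromination with NBS in MeCN should place bromine at the same carbon (para to the 3-methoxy group) to give the aryl bromide F4. Pd-catalysed reductive carbonylation (Pd(OAc)2, di(1-adamantyl)-n-butylphosphine, CO/H2, TMEDA, toluene, 100 °C) then converts it into aldehyde 13 without a Lewis acid.

Step 9. BBr3 may attack the styrene-type double bond or the pyranone of the finished skeleton, or the polar product may be lost on work-up. Fallback, setting out from 13 and coming back at 16: the order is changed so that BBr3 meets no dihydronaphthalene. BBr3 on 13 cleaves the four tert-butyl esters and both methyl ethers to the catechol aldehyde tetra-acid F5. The Knoevenagel–Doebner closure (pyridine, 80 °C), which tolerates free catechols as in the classical preparation of caffeic acid, should then give 16 directly.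

**Further compounds**

F1 | step 4 | tert-butyl (4R)-4-(3,4-dimethoxyphenyl)-2-hydroxy-5-oxo-3,4-dihydro-2H,5H-pyrano[4,3-b]pyran-7-carboxylate | O=c1oc(C(=O)OC(C)(C)C)cc2c1[C@@H](c1ccc(OC)c(OC)c1)CC(O)O2
F2 | step 4 | tert-butyl (3R,4R)-3-[bis(tert-butoxycarbonyl)methyl]-4-(3,4-dimethoxyphenyl)-2-hydroxy-5-oxo-3,4-dihydro-2H,5H-pyrano[4,3-b]pyran-7-carboxylate | O=c1oc(C(=O)OC(C)(C)C)cc2c1[C@@H](c1ccc(OC)c(OC)c1)[C@H](C(C(=O)OC(C)(C)C)C(=O)OC(C)(C)C)C(O)O2
F3 | step 4 | tert-butyl (3R,4R)-3-[bis(tert-butoxycarbonyl)methyl]-4-(3,4-dimethoxyphenyl)-2,5-dioxo-3,4-dihydro-2H,5H-pyrano[4,3-b]pyran-7-carboxylate | O=c1oc(C(=O)OC(C)(C)C)cc2c1[C@@H](c1ccc(OC)c(OC)c1)[C@H](C(C(=O)OC(C)(C)C)C(=O)OC(C)(C)C)C(=O)O2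
F4 | step 7 | tri-tert-butyl (2R,3S)-3-(2-bromo-4,5-dimethoxyphenyl)-3-[6-(tert-butoxycarbonyl)-2-oxo-2H-pyran-3-yl]propane-1,1,2-tricarboxylate (same spatial arrangement as 12) | CC(C)(C)OC(=O)[C@H]([C@H](c1cc(OC)c(OC)cc1Br)c1ccc(C(=O)OC(C)(C)C)oc1=O)C(C(=O)OC(C)(C)C)C(=O)OC(C)(C)C
F5 | step 9 | (2R,3R)-3-(6-carboxy-2-oxo-2H-pyran-3-yl)-3-(2-formyl-4,5-dihydroxyphenyl)propane-1,1,2-tricarboxylic acid | O=C(O)[C@H]([C@H](c1cc(O)c(O)cc1C=O)c1ccc(C(=O)O)oc1=O)C(C(=O)O)C(=O)O
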